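**Retrosynthetic overview**
1. The (Z)-coumarate is made last by Still–Gennari olefination of a C19 phosphonoacetate; the 13(16),14-diene comes from Stille vinylation of a C13 enol triflate.
2. The axial C8 tertiary alcohol comes from trans-diaxial Markovnikov oxymercuration of a Δ7 alkene.
3. Ring B (C9–C10 bond, C9 and C10 stereocentres) comes from acid-mediated cation–olefin closure of a monocyclic triene; its (Z)-alkene (from nerylacetone) puts the C9 chain axial.
4. Ring A (quaternary C4 and C5) comes from a catalytic enantioselective Diels–Alder reaction of methacrolein with an acyclic (E)-diene made from nerylacetone.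
5. Ring order: ring A first (Diels–Alder), then ring B (cationic closure).

Assumption: isomerically pure nerylacetone, acid 9 and the chiral acid (S,S)-IDPi (BINOL-derived imidodiphosphorimidate Brønsted acid with 3,3′-aryl groups and N-triflyl groups) are purchasable; labdane numbering (C1–C20) is used for ring compounds, and the target SMILES corresponds to (4R,5S,8R,9R,10R).

Step 1
Reactants: 1 nerylacetone [(5Z)-6,10-dimethylundeca-5,9-dien-2-one]
Product: 3 (2E,6Z)-2,6-dimethyl-10-oxoundeca-2,6-dienal, via allylic alcohol 2 (not isolated)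
Conditions: SeO2 (0.3 equiv), t-BuOOH (3 equiv), CH2Cl2, 0 °C to rt; then MnO2, CH2Cl2, rt
Reagents that add atoms: tert-butyl hydroperoxide, CC(C)(C)OO
Why: SeO2-catalysed allylic oxidation (ene reaction then [2,3]-shift) selects the (E)-methyl of the terminal trisubstituted alkene, and MnO2 takes the allylic alcohol on to the (E)-enal without touching the (Z)-alkene or the ketone; no stereocentre is formed.

Step 2
Reactants: 3 (2E,6Z)-2,6-dimethyl-10-oxoundeca-2,6-dienal
Product: 4 (5Z,9E)-6,10-dimethyldodeca-5,9,11-trien-2-one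
Conditions: Ph3PCH3Br, n-BuLi, THF, 0 °C; then 3 (1.0 equiv ylide), −78 to 0 °C
Reagents that add atoms: methyltriphenylphosphonium bromide, C[P+](c1ccccc1)(c1ccccc1)c1ccccc1.[Br-]
Why: Wittig methylenation, in which the aldehyde reacts much faster than the methyl ketone at −78 °C with one equivalent of ylide, gives the (E)-1-alkyl-2-methylbutadiene with the alkene geometries retained.

Step 3
Reactants: 4 (5Z,9E)-6,10-dimethyldodeca-5,9,11-trien-2-one
Product: 5 (5Z,9E)-6,10-dimethyldodeca-1,5,9,11-tetraen-2-yl trifluoromethanesulfonate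
Conditions: LiN(i-Pr)2, THF, −78 °C; then Comins' reagent, −78 to 0 °C
Reagents that add atoms: Comins' reagent [N-(5-chloropyridin-2-yl)-N-(trifluoromethanesulfonyl)trifluoromethanesulfonamide], FC(F)(F)S(=O)(=O)N(c1ccc(Cl)cn1)S(=O)(=O)C(F)(F)F
Why: kinetic deprotonation at the methyl group and O-sulfonylation give the terminal enol triflate, an acid-stable, non-nucleophilic placeholder for the 2-substituted butadiene that also stops the ketone from trapping the later C8 cation.

Step 4
Reactants: 5 (5Z,9E)-6,10-dimethyldodeca-1,5,9,11-tetraen-2-yl trifluoromethanesulfonate; 6 methacrolein (2-methylprop-2-enal)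
Product: 8 [(1R,2S)-1,3-dimethyl-2-[(3Z)-3-methyl-7-(trifluoromethanesulfonyloxy)octa-3,7-dien-1-yl]cyclohex-3-en-1-yl]methanol, via Diels–Alder aldehyde 7 (not isolated)
Conditions: (S,S)-IDPi (3 mol%), CH2Cl2, −60 °C; then NaBH4, EtOH, −40 to 0 °C
Reagents that add atoms: none
Why: Proposed new method: the confined chiral imidodiphosphorimidate acid activates methacrolein as an O–H···anion contact ion pair whose β-carbon bonds first to the unhindered CH2 terminus of the diene (asynchronous, "ortho" regiochemistry) with the formyl group endo, so this Diels–Alder reaction forms ring A and sets the quaternary C4 (CHO cis to the C5 chain) and C5 as (1R,2S) inside the chiral anion pocket; the closest known reaction types are imidodiphosphorimidate-catalysed Diels–Alder reactions of α-methylene ketones and unsaturated esters with simple dienes and oxazaborolidinium-catalysed Diels–Alder reactions of 2-substituted acroleins, neither shown for an α-branched enal with an unactivated acyclic 1,2-dialkyl diene; NaBH4 then removes the aldehyde before it can undergo Prins chemistry.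

Step 5
Reactants: 8 [(1R,2S)-1,3-dimethyl-2-[(3Z)-3-methyl-7-(trifluoromethanesulfonyloxy)octa-3,7-dien-1-yl]cyclohex-3-en-1-yl]methanol; 9 [bis(2,2,2-trifluoroethoxy)phosphoryl]acetic acid
Product: 10 [(1R,2S)-1,3-dimethyl-2-[(3Z)-3-methyl-7-(trifluoromethanesulfonyloxy)octa-3,7-dien-1-yl]cyclohex-3-en-1-yl]methyl [bis(2,2,2-trifluoroethoxy)phosphoryl]acetate
Conditions: EDC·HCl, DMAP (cat.), CH2Cl2, 0 °C to rt
Reagents that add atoms: none
Why: carbodiimide (Steglich) esterification of the primary alcohol installs the Still–Gennari phosphonate for the final olefination and masks the C19 oxygen, which as a free hydroxyl would capture the C10 cation as a bridged ether in the next step.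

Step 6
Reactants: 10 [(1R,2S)-1,3-dimethyl-2-[(3Z)-3-methyl-7-(trifluoromethanesulfonyloxy)octa-3,7-dien-1-yl]cyclohex-3-en-1-yl]methyl [bis(2,2,2-trifluoroethoxy)phosphoryl]acetate
Product: 11 (4R,5S,9S,10S)-13-(trifluoromethanesulfonyloxy)-14,15-dinorlabda-7,13(16)-dien-19-yl [bis(2,2,2-trifluoroethoxy)phosphoryl]acetate
Conditions: ClSO3H (5 equiv), 2-nitropropane, −78 °C
Reagents that add atoms: none
Why: cation–olefin cyclisation in which protonation of the ring alkene gives the tertiary C10 cation, C9 of the (Z)-alkene adds through a chair on the face away from the axial C19 group (trans-decalin, C10 methyl anti to H-5), C11 being cis to C7 in the alkene becomes axial at C9 (anti to the C10 methyl), and the C8 cation loses the aligned axial H-7 to give the Δ7 alkene (H-9 is equatorial and not aligned; the minor exocyclic isomer is separated).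

Step 7
Reactants: 11 (4R,5S,9S,10S)-13-(trifluoromethanesulfonyloxy)-14,15-dinorlabda-7,13(16)-dien-19-yl [bis(2,2,2-trifluoroethoxy)phosphoryl]acetate
Product: 13 (4R,5S,8R,9R,10R)-8-hydroxy-13-(trifluoromethanesulfonyloxy)-14,15-dinorlabd-13(16)-en-19-yl [bis(2,2,2-trifluoroethoxy)phosphoryl]acetate, via organomercurial 12 (not isolated)
Conditions: Hg(OAc)2, THF–H2O (1:1), rt; then NaBH4, 0 °C
Reagents that add atoms: water, O; mercury diacetate, CC(=O)O[Hg]OC(C)=O (retained in 12 only)
Why: oxymercuration–demercuration is Markovnikov and anti, and the mercurinium ion opens trans-diaxially, so water enters C8 axially (syn to the C10 methyl, anti to the axial C9 chain) while mercury sits axial at C7 and is then replaced by hydrogen, giving the axial 8-OH and equatorial 8-methyl of the target; the electron-poor enol triflate is inert.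

Step 8
Reactants: 13 (4R,5S,8R,9R,10R)-8-hydroxy-13-(trifluoromethanesulfonyloxy)-14,15-dinorlabd-13(16)-en-19-yl [bis(2,2,2-trifluoroethoxy)phosphoryl]acetate
Product: 14 (4R,5S,8R,9R,10R)-8-hydroxylabda-13(16),14-dien-19-yl [bis(2,2,2-trifluoroethoxy)phosphoryl]acetate
Conditions: CH2=CHSnBu3, Pd(PPh3)4 (5 mol%), LiCl, THF, 60 °C
Reagents that add atoms: tributyl(vinyl)stannane, C=C[Sn](CCCC)(CCCC)CCCC
Why: Stille coupling of the enol triflate with the vinylstannane forms the C13–C14 bond and the 2-substituted butadiene under neutral conditions that spare the phosphonoacetate and the tertiary alcohol; no stereocentre is touched.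

Step 9
Reactants: 14 (4R,5S,8R,9R,10R)-8-hydroxylabda-13(16),14-dien-19-yl [bis(2,2,2-trifluoroethoxy)phosphoryl]acetate; 15 4-[(tert-butyldimethylsilyl)oxy]benzaldehyde
Product: 17 (4R,5S,8R,9R,10R)-8-hydroxylabda-13(16),14-dien-19-yl (2Z)-3-(4-hydroxyphenyl)prop-2-enoate (target CNP0197278.6), via silyl ether 16 (not isolated)
Conditions: KN(SiMe3)2 (1.0 equiv), 18-crown-6, THF, −78 °C; then AcOH, Bu4NF, 0 °C
Reagents that add atoms: none
Why: Still–Gennari (Z-selective Horner–Wadsworth–Emmons) olefination, in which fast elimination from the kinetic adduct of the electron-poor bis(trifluoroethyl) phosphonate gives the (Z)-cinnamate; buffered fluoride then cleaves only the aryl silyl ether.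

**Compound list**
1 | nerylacetone, (5Z)-6,10-dimethylundeca-5,9-dien-2-one | CC(=O)CC/C=C(/C)CCC=C(C)C | starting material
2 | (5Z,9E)-11-hydroxy-6,10-dimethylundeca-5,9-dien-2-one | CC(=O)CC/C=C(/C)CC/C=C(\C)CO | intermediate
3 | (2E,6Z)-2,6-dimethyl-10-oxoundeca-2,6-dienal | CC(=O)CC/C=C(/C)CC/C=C(\C)C=O | intermediate
4 | (5Z,9E)-6,10-dimethyldodeca-5,9,11-trien-2-one | CC(=O)CC/C=C(/C)CC/C=C(\C)C=C | intermediate
5 | (5Z,9E)-6,10-dimethyldodeca-1,5,9,11-tetraen-2-yl trifluoromethanesulfonate | C=C(OS(=O)(=O)C(F)(F)F)CC/C=C(/C)CC/C=C(\C)C=C | intermediate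
6 | methacrolein, 2-methylprop-2-enal | CC(=C)C=O | starting material
7 | (1R,2S)-1,3-dimethyl-2-[(3Z)-3-methyl-7-(trifluoromethanesulfonyloxy)octa-3,7-dien-1-yl]cyclohex-3-ene-1-carbaldehyde | C=C(OS(=O)(=O)C(F)(F)F)CC/C=C(/C)CC[C@H]1C(C)=CCC[C@@]1(C)C=O | intermediate
8 | [(1R,2S)-1,3-dimethyl-2-[(3Z)-3-methyl-7-(trifluoromethanesulfonyloxy)octa-3,7-dien-1-yl]cyclohex-3-en-1-yl]methanol | C=C(OS(=O)(=O)C(F)(F)F)CC/C=C(/C)CC[C@H]1C(C)=CCC[C@@]1(C)CO | intermediate
9 | [bis(2,2,2-trifluoroethoxy)phosphoryl]acetic acid | OC(=O)CP(=O)(OCC(F)(F)F)OCC(F)(F)F | starting material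
10 | [(1R,2S)-1,3-dimethyl-2-[(3Z)-3-methyl-7-(trifluoromethanesulfonyloxy)octa-3,7-dien-1-yl]cyclohex-3-en-1-yl]methyl [bis(2,2,2-trifluoroethoxy)phosphoryl]acetate | C=C(OS(=O)(=O)C(F)(F)F)CC/C=C(/C)CC[C@H]1C(C)=CCC[C@@]1(C)COC(=O)CP(=O)(OCC(F)(F)F)OCC(F)(F)F | intermediate
11 | (4R,5S,9S,10S)-13-(trifluoromethanesulfonyloxy)-14,15-dinorlabda-7,13(16)-dien-19-yl [bis(2,2,2-trifluoroethoxy)phosphoryl]acetate | C=C(OS(=O)(=O)C(F)(F)F)CC[C@@H]1[C@]2(C)CCC[C@@](C)(COC(=O)CP(=O)(OCC(F)(F)F)OCC(F)(F)F)[C@H]2CC=C1C | intermediate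
12 | (4R,5S,7S,8S,9R,10R)-7-(acetoxymercurio)-8-hydroxy-13-(trifluoromethanesulfonyloxy)-14,15-dinorlabd-13(16)-en-19-yl [bis(2,2,2-trifluoroethoxy)phosphoryl]acetate | C=C(OS(=O)(=O)C(F)(F)F)CC[C@@H]1[C@]2(C)CCC[C@@](C)(COC(=O)CP(=O)(OCC(F)(F)F)OCC(F)(F)F)[C@H]2C[C@H]([Hg]OC(C)=O)[C@@]1(C)O | intermediate
13 | (4R,5S,8R,9R,10R)-8-hydroxy-13-(trifluoromethanesulfonyloxy)-14,15-dinorlabd-13(16)-en-19-yl [bis(2,2,2-trifluoroethoxy)phosphoryl]acetate | C=C(OS(=O)(=O)C(F)(F)F)CC[C@@H]1[C@]2(C)CCC[C@@](C)(COC(=O)CP(=O)(OCC(F)(F)F)OCC(F)(F)F)[C@H]2CC[C@@]1(C)O | intermediate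
14 | (4R,5S,8R,9R,10R)-8-hydroxylabda-13(16),14-dien-19-yl [bis(2,2,2-trifluoroethoxy)phosphoryl]acetate | C=CC(=C)CC[C@@H]1[C@]2(C)CCC[C@@](C)(COC(=O)CP(=O)(OCC(F)(F)F)OCC(F)(F)F)[C@H]2CC[C@@]1(C)O | intermediate
15 | 4-[(tert-butyldimethylsilyl)oxy]benzaldehyde | O=Cc1ccc(O[Si](C)(C)C(C)(C)C)cc1 | starting material
16 | (4R,5S,8R,9R,10R)-8-hydroxylabda-13(16),14-dien-19-yl (2Z)-3-[4-[(tert-butyldimethylsilyl)oxy]phenyl]prop-2-enoate | C=CC(=C)CC[C@@H]1[C@]2(C)CCC[C@@](C)(COC(=O)/C=C\c3ccc(O[Si](C)(C)C(C)(C)C)cc3)[C@H]2CC[C@@]1(C)O | intermediate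
17 | (4R,5S,8R,9R,10R)-8-hydroxylabda-13(16),14-dien-19-yl (2Z)-3-(4-hydroxyphenyl)prop-2-enoate | C=CC(=C)CC[C@@H]1[C@]2(C)CCC[C@@](C)(COC(=O)/C=C\c3ccc(O)cc3)[C@H]2CC[C@@]1(C)O | target

**Step count and weak points**
Total steps: 9. Longest linear sequence: 9 steps (1 to 17); compounds 6, 9 and 15 are bought.

Step 4 (the proposed new step) is the most likely to fail: it needs "ortho" regiochemistry with a 1,2-dialkyl diene, endo selectivity, face selectivity and tolerance of the polyene to a strong acid. The fallback sets out from 5 and 6 and replaces Brønsted-acid ion pairing by covalent chiral boron Lewis-acid activation, which is known chemistry for 2-methylacrolein with acyclic dienes. The triflimide-activated oxazaborolidine from α,α-diphenylprolinol and o-tolylboron (10–20 mol%, CH2Cl2, −78 °C; the enantiomer that gives the (1R,2S) adduct) delivers aldehyde 7. The same NaBH4 quench comes back to the route at 8. This fallback makes no compound outside the list (F0).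

Step 6 is the second risk: the phosphonoacetate may not survive chlorosulfonic acid, and cis-fused or exocyclic isomers may form. The fallback sets out from 8 and carries the C19 oxygen as a simple acetate through the acid and mercury steps. Ac2O and pyridine give the monocyclic acetate F1. FSO3H in 2-nitropropane at −78 °C closes ring B to the bicyclic Δ7 acetate F2. Hg(OAc)2 in aqueous THF gives the organomercurial acetate F3, which NaBH4 reduces in the same flask to the hydroxy acetate F4. i-Bu2AlH at −78 °C removes the acetate to give the diol F5. EDC coupling with 9, selective for the primary hydroxyl over the tertiary one, comes back to the route at 13.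

Step 7 is the third risk: mercuration of the hindered trisubstituted alkene may be slow, or the trans-diaxial preference may erode. The fallback sets out from 11 and uses a halohydrin instead. N-Bromosuccinimide in aqueous THF at 0 °C gives the bromohydrin F6 by Markovnikov, anti, diaxial opening of the bromonium ion (7-Br axial, 8-OH axial). Bu3SnH with AIBN in toluene at 80 °C removes the bromine and comes back to the route at 13.

**Further compounds**
F0 | step 4 | none | none
F1 | step 6 | monocyclic acetate, [(1R,2S)-1,3-dimethyl-2-[(3Z)-3-methyl-7-(trifluoromethanesulfonyloxy)octa-3,7-dien-1-yl]cyclohex-3-en-1-yl]methyl acetate | C=C(OS(=O)(=O)C(F)(F)F)CC/C=C(/C)CC[C@H]1C(C)=CCC[C@@]1(C)COC(C)=O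
F2 | step 6 | bicyclic Δ7 acetate, (4R,5S,9S,10S)-13-(trifluoromethanesulfonyloxy)-14,15-dinorlabda-7,13(16)-dien-19-yl acetate | C=C(OS(=O)(=O)C(F)(F)F)CC[C@@H]1[C@]2(C)CCC[C@@](C)(COC(C)=O)[C@H]2CC=C1C
F3 | step 6 | organomercurial acetate, (4R,5S,7S,8S,9R,10R)-7-(acetoxymercurio)-8-hydroxy-13-(trifluoromethanesulfonyloxy)-14,15-dinorlabd-13(16)-en-19-yl acetate | C=C(OS(=O)(=O)C(F)(F)F)CC[C@@H]1[C@]2(C)CCC[C@@](C)(COC(C)=O)[C@H]2C[C@H]([Hg]OC(C)=O)[C@@]1(C)O
F4 | step 6 | hydroxy acetate, (4R,5S,8R,9R,10R)-8-hydroxy-13-(trifluoromethanesulfonyloxy)-14,15-dinorlabd-13(16)-en-19-yl acetate | C=C(OS(=O)(=O)C(F)(F)F)CC[C@@H]1[C@]2(C)CCC[C@@](C)(COC(C)=O)[C@H]2CC[C@@]1(C)O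
F5 | step 6 | diol, (4R,5S,8R,9R,10R)-8,19-dihydroxy-14,15-dinorlabd-13(16)-en-13-yl trifluoromethanesulfonate | C=C(OS(=O)(=O)C(F)(F)F)CC[C@@H]1[C@]2(C)CCC[C@@](C)(CO)[C@H]2CC[C@@]1(C)O
F6 | step 7 | bromohydrin, (4R,5S,7S,8S,9R,10R)-7-bromo-8-hydroxy-13-(trifluoromethanesulfonyloxy)-14,15-dinorlabd-13(16)-en-19-yl [bis(2,2,2-trifluoroethoxy)phosphoryl]acetate | C=C(OS(=O)(=O)C(F)(F)F)CC[C@@H]1[C@]2(C)CCC[C@@](C)(COC(=O)CP(=O)(OCC(F)(F)F)OCC(F)(F)F)[C@H]2C[C@H](Br)[C@@]1(C)O
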